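## Retrosynthetic overview
1. The target comes from one reductive global operation (ArC=O to ArCH2; three ArOMe and one ArOH to ArOSiEt3, then to ArOH) on an aryl benzyl ketone that already carries all four rings.
2. The C–D bridge comes from Pd enolate arylation of a ring C bromide with 2',3'-dimethoxyacetophenone (ring D).
3. The key disconnection is the ring B–O–ring C ether C–O bond. It is split into the ring B phenol O–H and a ring C ortho-quinone diazide made from 2-amino-4-bromophenol. Carbene O–H insertion places OAr ortho to the free OH and meta to Br.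
4. The A–B bridge comes from 9-BBN hydroboration of 4-acetoxystyrene and B-alkyl Suzuki–Miyaura coupling with 3-bromoanisole.
5. No ring is built. The four benzene rings are bought and joined in the order A–B, then B–O–C, then C–D.

Assumption: the target SMILES has no stereocentre and no stereogenic double bond, so the compound is achiral and no stereocontrol is needed.

## Route

Step 1
Reactants: 1 4-vinylphenyl acetate (4-acetoxystyrene); 2 3-bromoanisole
Product: 4 4-[2-(3-methoxyphenyl)ethyl]phenol, via alkylborane 3 (not isolated)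
Conditions: 9-BBN (1.1 equiv), THF, 0 °C to rt; then 2, PdCl2(dppf) (3 mol %), 3 M aq NaOH (5 equiv), 65 °C
Reagents that add atoms: none
Why: Anti-Markovnikov hydroboration of the styrene followed by B-alkyl Suzuki–Miyaura coupling gives the saturated A–B bridge directly, the aqueous NaOH needed for transmetalation also saponifies the aryl acetate in the same pot, and no stereocentre is formed.

Step 2
Reactants: 5 2-amino-4-bromophenol; 4 4-[2-(3-methoxyphenyl)ethyl]phenol
Product: 8 4-bromo-2-{4-[2-(3-methoxyphenyl)ethyl]phenoxy}phenol, via diazonium chloride 6 (not isolated), via quinone diazide 7 (not isolated)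
Conditions: 5, NaNO2, aq HCl, 0 °C; NaOAc to pH 6, extract into ClCH2CH2Cl, dry (Na2SO4); solution added over 3 h to 4 (1.3 equiv), Rh2(OAc)4 (1 mol %), 4 Å MS, ClCH2CH2Cl, 60 °C, dark
Reagents that add atoms: none
Why: Proposed new method: dirhodium-catalysed O–H insertion of a monocyclic ortho-quinone diazide into a phenol to give a 2-aryloxyphenol, in which Rh2(OAc)4 expels N2 from 7 to give an electrophilic quinoid carbene (a metal-bound 2-oxidoaryl cation equivalent), the phenolic oxygen of 4 adds to the carbene carbon to form an oxonium ylide, and proton transfer to the quinoid oxygen restores aromaticity, so the C–O bond can form only at the carbon that carried nitrogen (ortho to OH, meta to Br) under neutral conditions that leave C–Br intact; the closest known reaction types are Rh-carbene O–H insertion of diazocarbonyl compounds and of diazonaphthoquinones into aliphatic alcohols and quinoid-carbene transfer to arenes and alkenes, and no stereocentre is formed.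

Step 3
Reactants: 8 4-bromo-2-{4-[2-(3-methoxyphenyl)ethyl]phenoxy}phenol; 9 1-(2,3-dimethoxyphenyl)ethanone
Product: 10 1-(2,3-dimethoxyphenyl)-2-(4-hydroxy-3-{4-[2-(3-methoxyphenyl)ethyl]phenoxy}phenyl)ethanone
Conditions: 9 (1.3 equiv), Pd2(dba)3 (1.5 mol %), XPhos (6 mol %), NaOtBu (3.3 equiv), 1,4-dioxane, 80 °C
Reagents that add atoms: none
Why: In this Buchwald–Hartwig-type Pd-catalysed α-arylation of an aryl methyl ketone enolate, the bulky biaryl phosphine lets zerovalent palladium insert into the electron-rich C–Br bond of the sodium phenoxide of 8 (unprotected bromophenols are established partners in enolate arylation), C–C reductive elimination outruns C–O coupling, the product rests as a hindered enolate that resists a second arylation, and no stereocentre is formed.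

Step 4
Reactants: 10 1-(2,3-dimethoxyphenyl)-2-(4-hydroxy-3-{4-[2-(3-methoxyphenyl)ethyl]phenoxy}phenyl)ethanone
Product: 12 3-[2-(4-hydroxy-3-{4-[2-(3-hydroxyphenyl)ethyl]phenoxy}phenyl)ethyl]benzene-1,2-diol (target), via tetrasilyl ether 11 (not isolated)
Conditions: B(C6F5)3 (10 mol %), Et3SiH (10 equiv), CH2Cl2, rt; then 1 M aq HCl, THF, rt
Reagents that add atoms: none
Why: In this B(C6F5)3-catalysed hydrosilane reduction (Piers-type Si–H activation), the free phenol is silylated, the aryl ketone is deoxygenated to CH2 through its benzylic silyl ether, and only sp3 C–O bonds are cleaved, so the three methyl ethers become silyl ethers plus methane while the diaryl ether survives, and mild acid then frees the four phenols without exposing the catechol to base or air.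

## Compound list
1 | 4-vinylphenyl acetate | CC(=O)Oc1ccc(C=C)cc1 | starting material
2 | 3-bromoanisole | COc1cccc(Br)c1 | starting material
3 | 4-[2-(9-borabicyclo[3.3.1]nonan-9-yl)ethyl]phenyl acetate | CC(=O)Oc1ccc(CCB2C3CCCC2CCC3)cc1 | intermediate
4 | 4-[2-(3-methoxyphenyl)ethyl]phenol | COc1cccc(CCc2ccc(O)cc2)c1 | intermediate
5 | 2-amino-4-bromophenol | Nc1cc(Br)ccc1O | starting material
6 | 5-bromo-2-hydroxybenzenediazonium chloride | Oc1ccc(Br)cc1[N+]#N.[Cl-] | intermediate
7 | 4-bromo-6-diazocyclohexa-2,4-dien-1-one | O=C1C=CC(Br)=CC1=[N+]=[N-] | intermediate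
8 | 4-bromo-2-{4-[2-(3-methoxyphenyl)ethyl]phenoxy}phenol | COc1cccc(CCc2ccc(Oc3cc(Br)ccc3O)cc2)c1 | intermediate
9 | 1-(2,3-dimethoxyphenyl)ethanone | CC(=O)c1cccc(OC)c1OC | starting material
10 | 1-(2,3-dimethoxyphenyl)-2-(4-hydroxy-3-{4-[2-(3-methoxyphenyl)ethyl]phenoxy}phenyl)ethanone | COc1cccc(CCc2ccc(Oc3cc(CC(=O)c4cccc(OC)c4OC)ccc3O)cc2)c1 | intermediate
11 | tetrakis(O-triethylsilyl) ether of 12 (all four phenolic oxygens carry SiEt3) | CC[Si](CC)(CC)Oc1cccc(CCc2ccc(Oc3cc(CCc4cccc(O[Si](CC)(CC)CC)c4O[Si](CC)(CC)CC)ccc3O[Si](CC)(CC)CC)cc2)c1 | intermediate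
12 | 3-[2-(4-hydroxy-3-{4-[2-(3-hydroxyphenyl)ethyl]phenoxy}phenyl)ethyl]benzene-1,2-diol (achiral) | Oc1cccc(CCc2ccc(Oc3cc(CCc4cccc(O)c4O)ccc3O)cc2)c1 | target

## Step count and risks
Total step count: 4. Longest linear sequence: 4 (steps 1 to 4).

The three steps most likely to fail are steps 2, 3 and 4.

**Step 2 (the new step).** The risks are these:
- Wolff ring contraction of 7.
- C–H arylation of the anisole or phenol ring of 4 in place of O–H insertion.
- A second insertion into the OH of 8.
- Sluggish loss of N2.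

The fallback uses known chemistry, sets out from 4 and comes back at 8. SNAr of 4 on commercial 4-bromo-2-fluorobenzaldehyde (K2CO3, DMF, 90 °C; the fluoride ortho to the formyl group is displaced) gives 4-bromo-2-{4-[2-(3-methoxyphenyl)ethyl]phenoxy}benzaldehyde F1. Baeyer–Villiger oxidation (mCPBA, CH2Cl2, rt) gives 4-bromo-2-{4-[2-(3-methoxyphenyl)ethyl]phenoxy}phenyl formate F2. Aqueous NaOH in MeOH then cleaves the formate to 8.

**Step 3.** The risks are slow oxidative addition into the bromophenoxide, poor solubility of the sodium phenoxide, and diarylation.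

The fallback sets out from 8 and comes back at 11. Wittig methylenation of commercial 2,3-dimethoxybenzaldehyde (Ph3PCH3Br, KOtBu, THF) gives 1-ethenyl-2,3-dimethoxybenzene F3. Hydroboration with 9-BBN gives 9-[2-(2,3-dimethoxyphenyl)ethyl]-9-borabicyclo[3.3.1]nonane F4. B-alkyl Suzuki–Miyaura coupling with 8 (PdCl2(dppf), aq NaOH, THF, 65 °C) gives 4-[2-(2,3-dimethoxyphenyl)ethyl]-2-{4-[2-(3-methoxyphenyl)ethyl]phenoxy}phenol F5. Under the B(C6F5)3/Et3SiH conditions of step 4, F5 is silylated and demethylated to 11.

**Step 4.** The risks are incomplete cleavage of the hindered 2-methoxy group on ring D, elimination of the benzylic silyl ether to a stilbene, and poisoning of the borane by moisture.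

The fallback sets out from 10 and comes back at 12. BBr3 (CH2Cl2, −78 °C to rt) gives 1-(2,3-dihydroxyphenyl)-2-(4-hydroxy-3-{4-[2-(3-hydroxyphenyl)ethyl]phenoxy}phenyl)ethanone F6. Hydrogenolysis of the aryl ketone (H2, Pd/C, AcOH, cat. H2SO4, 50 °C) then gives 12.

## Further compounds
F1 | step 2 | 4-bromo-2-{4-[2-(3-methoxyphenyl)ethyl]phenoxy}benzaldehyde | COc1cccc(CCc2ccc(Oc3cc(Br)ccc3C=O)cc2)c1
F2 | step 2 | 4-bromo-2-{4-[2-(3-methoxyphenyl)ethyl]phenoxy}phenyl formate | COc1cccc(CCc2ccc(Oc3cc(Br)ccc3OC=O)cc2)c1
F3 | step 3 | 1-ethenyl-2,3-dimethoxybenzene | C=Cc1cccc(OC)c1OC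
F4 | step 3 | 9-[2-(2,3-dimethoxyphenyl)ethyl]-9-borabicyclo[3.3.1]nonane | COc1cccc(CCB2C3CCCC2CCC3)c1OC
F5 | step 3 | 4-[2-(2,3-dimethoxyphenyl)ethyl]-2-{4-[2-(3-methoxyphenyl)ethyl]phenoxy}phenol | COc1cccc(CCc2ccc(Oc3cc(CCc4cccc(OC)c4OC)ccc3O)cc2)c1
F6 | step 4 | 1-(2,3-dihydroxyphenyl)-2-(4-hydroxy-3-{4-[2-(3-hydroxyphenyl)ethyl]phenoxy}phenyl)ethanone | Oc1cccc(CCc2ccc(Oc3cc(CC(=O)c4cccc(O)c4O)ccc3O)cc2)c1
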